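**Retrosynthetic overview**
1. Target ⇐ triacetylation of macrocyclic pentaol 33 ⇐ ring-closing ene–yne metathesis of 31 (ten-membered ring closed last; C3=C4 formed, C16 from ethylene).
2. γ-Lactone and C6–C9 ⇐ anti-chloropropargylation of a C7 aldehyde (C6–C7), propionate aldol on a C8 α-keto ester (C8–C17), diazoacetate aldol on the ring A C9 aldehyde (C8–C9).
3. Ring A 11,12-cis-diol ⇐ OsO4 on a cyclohexadiene (from the enone by methylation and enol-triflate reduction); C2 carbinol ⇐ vinylzinc addition.
4. Ring A with C1/C10 ⇐ hydrogen-bond-catalysed asymmetric Diels–Alder reaction of aminosiloxydiene 1 with enal 2.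
5. Ring order: ring A → γ-lactone → ten-membered ring.

Positions are given in briarane numbering (C1 quaternary, C2–C9 ring chain, C10–C14 ring A, C17–C19 lactone). Where no descriptor is given, a stereocentre has the spatial arrangement drawn in the SMILES (that of the target).

Assumption: 2 is taken as a commercial building block, and for the chiral catalyst of step 2 the enantiomer named is the one expected to give the drawn configuration; the antipode would be used if the sense proved opposite.

**Step 1**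
Reactants: 1 (E)-3-(tert-butyldimethylsilyloxy)-N,N-dimethylbuta-1,3-dien-1-amine; 2 (E)-4,4-dimethoxy-2-methylbut-2-enal
Product: 4 (1S,6S)-6-(dimethoxymethyl)-1-methyl-4-oxocyclohex-2-ene-1-carbaldehyde, via amino silyl enol ether cycloadduct 3 (not isolated)
Conditions: 1-naphthyl-TADDOL (20 mol %; enantiomer chosen for the drawn configuration), toluene, −40 °C; then AcCl, CH2Cl2, −78 °C
Reagents that add atoms: none
Why: Proposed new method: a hydrogen-bond-catalysed asymmetric Diels–Alder reaction of an aminosiloxydiene with an α,β-disubstituted enal, shown so far only for α-substituted acroleins (closest known reaction: the TADDOL-catalysed cycloaddition of 1 with methacrolein), in which the diol activates the formyl group of 2 by one hydrogen bond while a naphthyl group shields one face, the CH2 terminus of 1 bonds to the acetal-bearing β-carbon (the withdrawing acetal offsets the extra substituent) and the aminated terminus to the α-carbon, so that ring A forms with the quaternary C1 set enantioselectively and C10 set trans to it by suprafacial transfer of the E-geometry, before AcCl-induced loss of the amine and silyl groups unveils the enone.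

**Step 2**
Reactants: 4 (1S,6S)-6-(dimethoxymethyl)-1-methyl-4-oxocyclohex-2-ene-1-carbaldehyde; 5 vinylmagnesium bromide
Product: 7 (4S,5S)-5-(dimethoxymethyl)-4-[(1R)-1-hydroxyprop-2-en-1-yl]-4-methylcyclohex-2-en-1-one, via divinylzinc 6 (not isolated)
Conditions: 5 (2 equiv), ZnCl2 (1 equiv), Et2O/1,4-dioxane, 0 °C, MgBrCl filtered off; then 4, (+)-MIB [(2R)-3-exo-morpholinoisoborneol] (10 mol %), toluene, −20 °C; aqueous NH4Cl
Reagents that add atoms: none
Why: Catalytic asymmetric alkenylzinc addition to an aldehyde (Oppolzer-type vinylation) in which the zinc aminoalkoxide of MIB delivers a vinyl group of 6 to one face of the neopentylic formyl group under reagent control (2R), while organozinc species do not add to the enone.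

**Step 3**
Reactants: 7 (4S,5S)-5-(dimethoxymethyl)-4-[(1R)-1-hydroxyprop-2-en-1-yl]-4-methylcyclohex-2-en-1-one
Product: 8 (4S,5S)-4-[(1R)-1-(tert-butyldimethylsilyloxy)prop-2-en-1-yl]-5-(dimethoxymethyl)-4-methylcyclohex-2-en-1-one
Conditions: tBuMe2SiOTf, 2,6-lutidine, CH2Cl2, −78 °C
Reagents that add atoms: tert-butyldimethylsilyl trifluoromethanesulfonate CC(C)(C)[Si](C)(C)OS(=O)(=O)C(F)(F)F
Why: Silylation of the hindered secondary allylic alcohol with the silyl triflate touches no stereocentre and at −78 °C does not enolise the enone.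

**Step 4**
Reactants: 8 (4S,5S)-4-[(1R)-1-(tert-butyldimethylsilyloxy)prop-2-en-1-yl]-5-(dimethoxymethyl)-4-methylcyclohex-2-en-1-one
Product: 10 (4S,5S,6S)-4-[(1R)-1-(tert-butyldimethylsilyloxy)prop-2-en-1-yl]-5-(dimethoxymethyl)-4,6-dimethylcyclohex-2-en-1-one, via lithium dienolate 9 (not isolated)
Conditions: LiN(iPr)2, THF, −78 °C; MeI, DMPU, −78 to −30 °C
Reagents that add atoms: iodomethane CI
Why: Kinetic α′-deprotonation of the enone (the γ-carbon is quaternary, so only this enolate can form) and SN2 C-methylation anti to the adjacent C10 acetal group install C20, the new C11 centre being temporary because it becomes sp2 again in step 5.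

**Step 5**
Reactants: 10 (4S,5S,6S)-4-[(1R)-1-(tert-butyldimethylsilyloxy)prop-2-en-1-yl]-5-(dimethoxymethyl)-4,6-dimethylcyclohex-2-en-1-one
Product: 12 ring A dienyl triflate (C11=C12 enol triflate), via potassium dienolate 11 (not isolated)
Conditions: KN(SiMe3)2, THF, −78 °C; PhNTf2, −78 to 0 °C
Reagents that add atoms: N-phenylbis(trifluoromethanesulfonimide) O=S(=O)(N(c1ccccc1)S(=O)(=O)C(F)(F)F)C(F)(F)F
Why: Enol triflate formation in which the base removes the only remaining α-proton (C11–H) and the cross-conjugated potassium enolate is O-sulfonylated.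

**Step 6**
Reactants: 12 ring A dienyl triflate
Product: 13 ring A cyclohexa-1,3-diene (C11=C12 and C13=C14)
Conditions: Pd(OAc)2 (5 mol %), PPh3 (10 mol %), HCO2H, nBu3N, DMF, 60 °C
Reagents that add atoms: none
Why: Palladium-catalysed formate reduction of an enol triflate (oxidative addition to zerovalent palladium then hydride transfer from formate with loss of CO2 then reductive elimination) gives the diene without touching the stereocentres.

**Step 7**
Reactants: 13 ring A cyclohexa-1,3-diene
Product: 14 11,12-cis-diol dimethyl acetal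
Conditions: OsO4 (2 mol %), N-methylmorpholine N-oxide, acetone/H2O, 0 °C
Reagents that add atoms: N-methylmorpholine N-oxide C[N+]1([O-])CCOCC1; water O
Why: Upjohn dihydroxylation adds suprafacially to the more electron-rich trisubstituted C11=C12 bond on the face anti to the C10 substituent, which fixes the tertiary C11 and secondary C12 carbinols cis to each other and trans to C9, while the C13=C14 bond beside the quaternary carbon and the hindered silyloxyallyl vinyl group react more slowly.

**Step 8**
Reactants: 14 11,12-cis-diol dimethyl acetal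
Product: 15 C9 aldehyde diol
Conditions: oxalic acid (10% aqueous), THF, 23 °C
Reagents that add atoms: water O
Why: Mild acid-catalysed acetal hydrolysis frees the C9 aldehyde, the trans disposition of both hydroxyls to the formyl group ruling out lactol formation and the silyl ether surviving.

**Step 9**
Reactants: 15 C9 aldehyde diol; 16 ethyl diazoacetate
Product: 18 β-hydroxy-α-diazo ester (9R), via ethyl lithiodiazoacetate 17 (not isolated)
Conditions: 16, LiN(iPr)2 (3.3 equiv each), THF, −78 °C; then 15, −78 °C, 20 min; AcOH, −78 °C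
Reagents that add atoms: none
Why: Aldol-type addition of a lithiated diazoacetate to an aldehyde in which the C11 lithium alkoxide and the formyl oxygen share lithium in a six-membered β-chelate and the nucleophile attacks the face away from the two axial methyl groups (C15 and C20) to set 9R, the cold acidic quench preventing retro-aldol cleavage.

**Step 10**
Reactants: 18 β-hydroxy-α-diazo ester
Product: 19 β-hydroxy-α-keto ester (C8 ketone)
Conditions: dimethyldioxirane (1.1 equiv), acetone, −40 to 0 °C
Reagents that add atoms: dimethyldioxirane CC1(C)OO1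
Why: Dioxirane oxidation of a diazo compound transfers oxygen to the nucleophilic diazo carbon with loss of N2 much faster than the deactivated alkenes are epoxidised at this temperature, and C9 is untouched.

**Step 11**
Reactants: 19 β-hydroxy-α-keto ester; 20 tert-butyl propanoate
Product: 22 aldol adduct (C8 tertiary carbinol with C7 ethyl ester and C19 tert-butyl ester), via lithium E-enolate 21 (not isolated)
Conditions: 20, LiN(iPr)2 (5 equiv each), THF, −78 °C; then 19, −78 °C, 1 h; AcOH, −78 °C
Reagents that add atoms: none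
Why: Chelation-controlled (Cram chelate) ester-enolate aldol addition to a ketone in which lithium bridges the C9 alkoxide and the ketone oxygen so that the enolate attacks the face flanked by H9 (8,9-erythro, 8R), and the Zimmerman–Traxler chair of the E(O)-enolate with the chelated C9 arm axial places the C17 methyl anti to the new hydroxyl (17R), the tert-butyl ester resisting lactonisation by the C9 alkoxide.

**Step 12**
Reactants: 22 aldol adduct
Product: 23 tetrakis(triethylsilyl) ether (O8, O9, O11, O12)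
Conditions: Et3SiOTf (8 equiv), 2,6-lutidine, CH2Cl2, 0 to 23 °C
Reagents that add atoms: triethylsilyl trifluoromethanesulfonate CC[Si](CC)(CC)OS(=O)(=O)C(F)(F)F
Why: Exhaustive O-silylation with the reactive silyl triflate caps the two secondary and two tertiary hydroxyls, which blocks chelation at O8 for step 14 and shields the alcohols from the hydride.

**Step 13**
Reactants: 23 tetrakis(triethylsilyl) ether
Product: 24 C7 aldehyde
Conditions: iBu2AlH (1.3 equiv), toluene, −78 °C; aqueous potassium sodium tartrate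
Reagents that add atoms: none
Why: Partial hydride reduction of an ester in which the α-silyloxy ethyl ester gives a tetrahedral aluminium hemiacetal that is stable at −78 °C and collapses to the non-enolisable aldehyde on work-up, whereas the tert-butyl ester is inert.

**Step 14**
Reactants: 24 C7 aldehyde; 25 3-chloro-1-(trimethylsilyl)prop-1-yne
Product: 28 anti-chlorohydrin (C7–OH and C6–Cl), via chloropropargyllithium 26 (not isolated), via chloroallenylzinc bromide 27 (not isolated)
Conditions: 25, n-BuLi, THF/Et2O, −90 °C; ZnBr2, −78 °C; then 24, −78 to −30 °C; aqueous NH4Cl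
Reagents that add atoms: none
Why: Carbonyl addition of a propargylic zinc carbenoid through a cyclic SE2′ transition state gives the anti chlorohydrin, so C6 (6S) is fixed relative to C7, and polar Felkin–Anh control with the non-chelating C8 silyloxy group anti to the nucleophile and the bulky C9 arm inside sets 7R.

**Step 15**
Reactants: 28 anti-chlorohydrin
Product: 30 β-hydroxy-γ-lactone (2-O-silyl and alkynylsilane retained), via hydroxy acid 29 (not isolated)
Conditions: CF3CO2H/CH2Cl2 (1:4), H2O (5 equiv), 0 to 23 °C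
Reagents that add atoms: none
Why: Acidolysis of the tert-butyl ester and the triethylsilyl ethers is followed by acid-catalysed γ-lactonisation of the C19 acid onto the 7-hydroxyl, which is far more accessible than O9 between two fully substituted carbons, giving the lactone with C6 and C9 trans as fixed in steps 11 and 14.

**Step 16**
Reactants: 30 β-hydroxy-γ-lactone
Product: 31 terminal alkyne pentaol
Conditions: Bu4NF, AcOH (1:1), THF, 0 to 23 °C
Reagents that add atoms: none
Why: Fluoride-mediated cleavage of the C(sp)–Si and O–Si bonds under acetic acid buffering avoids base-induced elimination of the propargylic chloride, retro-aldol opening of the β-hydroxy lactone and translactonisation.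

**Step 17**
Reactants: 31 terminal alkyne pentaol
Product: 33 macrocyclic pentaol (2,9,12-tris-O-deacetyl target), via triene 32 (not isolated)
Conditions: second-generation Grubbs catalyst RuCl2(=CHPh)(PCy3)(H2IMes) (15 mol %), ethylene (1 atm), toluene/1,2-dichloroethane (1 mM), 60 °C
Reagents that add atoms: ethene C=C
Why: Ring-closing ene–yne metathesis under ethylene (Mori conditions) first converts the terminal alkyne into the 2-substituted butadiene 32, whose monosubstituted vinyl group then undergoes ring-closing metathesis with the C2 vinyl group (helped by the free allylic hydroxyl) to close the ten-membered ring with the C5 exocyclic methylene in place and the 3Z alkene, the geometry the fused cyclodecadiene should favour under reversible conditions.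

**Step 18**
Reactants: 33 macrocyclic pentaol
Product: 34 target CNP0285654.4
Conditions: Ac2O, pyridine, DMAP (10 mol %), CH2Cl2, 0 to 23 °C
Reagents that add atoms: acetic anhydride CC(=O)OC(C)=O
Why: DMAP-catalysed acylation esterifies the three secondary hydroxyls (C2, C9, C12) while the tertiary C8 and C11 hydroxyls stay free, which gives the target without touching any stereocentre.

**Compound list**
1 | (E)-3-(tert-butyldimethylsilyloxy)-N,N-dimethylbuta-1,3-dien-1-amine | CN(C)/C=C/C(=C)O[Si](C)(C)C(C)(C)C | starting material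
2 | (E)-4,4-dimethoxy-2-methylbut-2-enal | COC(OC)/C=C(\C)C=O | starting material
3 | amino silyl enol ether cycloadduct, (1R,2S,6S)-4-(tert-butyldimethylsilyloxy)-2-(dimethylamino)-6-(dimethoxymethyl)-1-methylcyclohex-3-ene-1-carbaldehyde | O=C[C@@]1(C)[C@@H](N(C)C)C=C(O[Si](C)(C)C(C)(C)C)C[C@@H]1C(OC)OC | intermediate
4 | (1S,6S)-6-(dimethoxymethyl)-1-methyl-4-oxocyclohex-2-ene-1-carbaldehyde | O=C[C@@]1(C)C=CC(=O)C[C@@H]1C(OC)OC | intermediate
5 | vinylmagnesium bromide | C=C[Mg]Br | starting material
6 | divinylzinc | C=C[Zn]C=C | intermediate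
7 | (4S,5S)-5-(dimethoxymethyl)-4-[(1R)-1-hydroxyprop-2-en-1-yl]-4-methylcyclohex-2-en-1-one | C=C[C@@H](O)[C@@]1(C)C=CC(=O)C[C@@H]1C(OC)OC | intermediate
8 | (4S,5S)-4-[(1R)-1-(tert-butyldimethylsilyloxy)prop-2-en-1-yl]-5-(dimethoxymethyl)-4-methylcyclohex-2-en-1-one | C=C[C@@H](O[Si](C)(C)C(C)(C)C)[C@@]1(C)C=CC(=O)C[C@@H]1C(OC)OC | intermediate
9 | lithium dienolate of 8 (C11=C12–OLi) | C=C[C@@H](O[Si](C)(C)C(C)(C)C)[C@@]1(C)C=CC(O[Li])=C[C@@H]1C(OC)OC | intermediate
10 | (4S,5S,6S)-4-[(1R)-1-(tert-butyldimethylsilyloxy)prop-2-en-1-yl]-5-(dimethoxymethyl)-4,6-dimethylcyclohex-2-en-1-one | C=C[C@@H](O[Si](C)(C)C(C)(C)C)[C@@]1(C)C=CC(=O)[C@@H](C)[C@@H]1C(OC)OC | intermediate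
11 | potassium dienolate of 10 | C=C[C@@H](O[Si](C)(C)C(C)(C)C)[C@@]1(C)C=CC(O[K])=C(C)[C@@H]1C(OC)OC | intermediate
12 | ring A dienyl triflate (C11=C12 enol triflate, C13=C14; C1, C2, C10 as in 8) | C=C[C@@H](O[Si](C)(C)C(C)(C)C)[C@@]1(C)C=CC(OS(=O)(=O)C(F)(F)F)=C(C)[C@@H]1C(OC)OC | intermediate
13 | ring A cyclohexa-1,3-diene (C11=C12 and C13=C14, 11-methyl; C1, C2, C10 as in 8) | C=C[C@@H](O[Si](C)(C)C(C)(C)C)[C@@]1(C)C=CC=C(C)[C@@H]1C(OC)OC | intermediate
14 | 11,12-cis-diol dimethyl acetal (both hydroxyls on the face of the C2 side chain, trans to C9) | C=C[C@@H](O[Si](C)(C)C(C)(C)C)[C@@]1(C)C=C[C@@H](O)[C@@](C)(O)[C@@H]1C(OC)OC | intermediate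
15 | C9 aldehyde diol | C=C[C@@H](O[Si](C)(C)C(C)(C)C)[C@@]1(C)C=C[C@@H](O)[C@@](C)(O)[C@@H]1C=O | intermediate
16 | ethyl diazoacetate | CCOC(=O)C=[N+]=[N-] | starting material
17 | ethyl lithiodiazoacetate | CCOC(=O)C([Li])=[N+]=[N-] | intermediate
18 | β-hydroxy-α-diazo ester (9R; ethyl 2-diazo-3-hydroxypropanoate on C10) | C=C[C@@H](O[Si](C)(C)C(C)(C)C)[C@@]1(C)C=C[C@@H](O)[C@@](C)(O)[C@@H]1[C@@H](O)C(=[N+]=[N-])C(=O)OCC | intermediate
19 | β-hydroxy-α-keto ester (C8 ketone, C7 ethyl ester) | C=C[C@@H](O[Si](C)(C)C(C)(C)C)[C@@]1(C)C=C[C@@H](O)[C@@](C)(O)[C@@H]1[C@@H](O)C(=O)C(=O)OCC | intermediate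
20 | tert-butyl propanoate | CCC(=O)OC(C)(C)C | starting material
21 | lithium E-enolate of tert-butyl propanoate | C/C=C(/O[Li])OC(C)(C)C | intermediate
22 | aldol adduct (C8 tertiary carbinol bearing C7 ethyl ester and the C17-methyl C19 tert-butyl ester arm; 8,9-erythro, 17-methyl anti to 8-OH) | C=C[C@@H](O[Si](C)(C)C(C)(C)C)[C@@]1(C)C=C[C@@H](O)[C@@](C)(O)[C@@H]1[C@@H](O)[C@@](O)(C(=O)OCC)[C@@H](C)C(=O)OC(C)(C)C | intermediate
23 | tetrakis(triethylsilyl) ether of 22 (O8, O9, O11, O12) | C=C[C@@H](O[Si](C)(C)C(C)(C)C)[C@@]1(C)C=C[C@@H](O[Si](CC)(CC)CC)[C@@](C)(O[Si](CC)(CC)CC)[C@@H]1[C@@H](O[Si](CC)(CC)CC)[C@@](O[Si](CC)(CC)CC)(C(=O)OCC)[C@@H](C)C(=O)OC(C)(C)C | intermediate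
24 | C7 aldehyde | C=C[C@@H](O[Si](C)(C)C(C)(C)C)[C@@]1(C)C=C[C@@H](O[Si](CC)(CC)CC)[C@@](C)(O[Si](CC)(CC)CC)[C@@H]1[C@@H](O[Si](CC)(CC)CC)[C@@](O[Si](CC)(CC)CC)(C=O)[C@@H](C)C(=O)OC(C)(C)C | intermediate
25 | 3-chloro-1-(trimethylsilyl)prop-1-yne | ClCC#C[Si](C)(C)C | starting material
26 | 1-chloro-3-(trimethylsilyl)prop-2-yn-1-yllithium | [Li]C(Cl)C#C[Si](C)(C)C | intermediate
27 | 3-chloro-1-(trimethylsilyl)propa-1,2-dien-1-ylzinc bromide | ClC=C=C([Zn]Br)[Si](C)(C)C | intermediate
28 | anti-chlorohydrin (C7–OH, C6–Cl, silylalkyne) | C=C[C@@H](O[Si](C)(C)C(C)(C)C)[C@@]1(C)C=C[C@@H](O[Si](CC)(CC)CC)[C@@](C)(O[Si](CC)(CC)CC)[C@@H]1[C@@H](O[Si](CC)(CC)CC)[C@@](O[Si](CC)(CC)CC)([C@@H](O)[C@@H](Cl)C#C[Si](C)(C)C)[C@@H](C)C(=O)OC(C)(C)C | intermediate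
29 | C19 hydroxy acid (triethylsilyl and tert-butyl groups removed) | C=C[C@@H](O[Si](C)(C)C(C)(C)C)[C@@]1(C)C=C[C@@H](O)[C@@](C)(O)[C@@H]1[C@@H](O)[C@@](O)([C@@H](O)[C@@H](Cl)C#C[Si](C)(C)C)[C@@H](C)C(=O)O | intermediate
30 | β-hydroxy-γ-lactone (O7–C19; 2-O-silyl, alkynylsilane) | C=C[C@@H](O[Si](C)(C)C(C)(C)C)[C@@]1(C)C=C[C@@H](O)[C@@](C)(O)[C@@H]1[C@@H](O)[C@]2(O)[C@@H](C)C(=O)O[C@H]2[C@@H](Cl)C#C[Si](C)(C)C | intermediate
31 | terminal alkyne pentaol | C=C[C@@H](O)[C@@]1(C)C=C[C@@H](O)[C@@](C)(O)[C@@H]1[C@@H](O)[C@]2(O)[C@@H](C)C(=O)O[C@H]2[C@@H](Cl)C#C | intermediate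
32 | triene (C5 as 2-substituted buta-1,3-diene) | C=C[C@@H](O)[C@@]1(C)C=C[C@@H](O)[C@@](C)(O)[C@@H]1[C@@H](O)[C@]2(O)[C@@H](C)C(=O)O[C@H]2[C@@H](Cl)C(=C)C=C | intermediate
33 | macrocyclic pentaol (2,9,12-tris-O-deacetyl target, 3Z) | C=C1/C=C\[C@@H](O)[C@@]2(C)C=C[C@@H](O)[C@@](C)(O)[C@@H]2[C@@H](O)[C@]2(O)[C@@H](C)C(=O)O[C@H]2[C@H]1Cl | intermediate
34 | CNP0285654.4 (1S,2R,6S,7R,8R,9R,10S,11S,12R,17R; 3Z) | C=C1/C=C\[C@@H](OC(C)=O)[C@@]2(C)C=C[C@@H](OC(C)=O)[C@@](C)(O)[C@@H]2[C@@H](OC(C)=O)[C@]2(O)[C@@H](C)C(=O)O[C@H]2[C@H]1Cl | target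

**Totals**
Total step count: 18. Longest linear sequence: 18 (the route is linear from 1 and 2).

**Three steps most likely to fail**

Step 1 (the proposed Diels–Alder reaction). A trisubstituted enal may react too slowly or with poor face selectivity under diol catalysis. The fallback uses known chemistry, sets out from 1 and comes back at 8. The established TADDOL-catalysed cycloaddition of 1 with methacrolein gives the amino silyl enol ether cycloadduct F1, which AcCl converts into (S)-1-methyl-4-oxocyclohex-2-ene-1-carbaldehyde F2; here only the quaternary centre is set by catalysis. Vinylation as in step 2 gives the allylic alcohol F3 and silylation as in step 3 the silyl ether F4. Conjugate addition of nitromethane (DBU), anti to the bulky silyloxyallyl group, gives the nitromethyl ketone F5. A Nef reaction in methanol (NaOMe, then H2SO4/MeOH, −40 °C) turns the nitromethyl group into the dimethyl acetal F6. Saegusa oxidation, through the less substituted trimethylsilyl enol ether F7 (LiN(iPr)2, Me3SiCl) and Pd(OAc)2 in MeCN, introduces the C13=C14 double bond and gives 8.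

Step 14 (chloroallenylzinc addition). The aldehyde sits on a fully substituted carbon whose two carbon arms are both large, so the facial selectivity at C7 may be low. The fallback sets out from 24 and comes back at 28. Horner–Wadsworth–Emmons olefination with diethyl [3-(trimethylsilyl)prop-2-yn-1-yl]phosphonate (LiN(SiMe3)2, THF) gives the (E)-enyne F8. Shi epoxidation (fructose-derived ketone catalyst, KHSO5, buffered MeCN/H2O) gives the trans alkynyl epoxide F9 under catalyst control. Et2AlCl (CH2Cl2, −78 °C) opens F9 with inversion at the propargylic carbon, which gives 28 with the C7 hydroxyl from the epoxide oxygen and the chloride anti to it.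

Step 17 (ene–yne metathesis macrocyclisation). Ten-membered carbocycles close reluctantly, the wrong alkene geometry or a nine-membered exo product may compete, and the polyol is poorly soluble. The fallback sets out from 31 and comes back at 33, and it separates diene formation from ring closure. Cross ene–yne metathesis with ethylene at 23 °C (same ruthenium complex, CH2Cl2) is stopped at triene 32, which is isolated. Per-silylation (Me3SiOTf, 2,6-lutidine) gives the pentakis(trimethylsilyl) ether F10. The ring is then closed under kinetic Z-control with the monoaryloxide pyrrolide complex Mo(NAd)(CHCMe2Ph)(NC4H4)(OHIPT) (Ad = 1-adamantyl, HIPT = 2,6-bis(2,4,6-triisopropylphenyl)phenyl; benzene, reduced pressure, high dilution) to give the silylated macrocycle F11. HF·pyridine in THF then gives 33.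

**Further compounds**
F1 | step 1 | amino silyl enol ether cycloadduct of 1 and methacrolein | O=C[C@@]1(C)CCC(O[Si](C)(C)C(C)(C)C)=C[C@H]1N(C)C
F2 | step 1 | (S)-1-methyl-4-oxocyclohex-2-ene-1-carbaldehyde | O=C[C@@]1(C)CCC(=O)C=C1
F3 | step 1 | allylic alcohol, (S)-4-[(1R)-1-hydroxyprop-2-en-1-yl]-4-methylcyclohex-2-en-1-one | C=C[C@@H](O)[C@@]1(C)CCC(=O)C=C1
F4 | step 1 | silyl ether of F3 | C=C[C@@H](O[Si](C)(C)C(C)(C)C)[C@@]1(C)CCC(=O)C=C1
F5 | step 1 | nitromethyl ketone (C10 nitromethyl trans to the silyloxyallyl group) | C=C[C@@H](O[Si](C)(C)C(C)(C)C)[C@@]1(C)CCC(=O)C[C@@H]1C[N+](=O)[O-]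
F6 | step 1 | dimethyl acetal ketone | C=C[C@@H](O[Si](C)(C)C(C)(C)C)[C@@]1(C)CCC(=O)C[C@@H]1C(OC)OC
F7 | step 1 | trimethylsilyl enol ether (C12=C13) | C=C[C@@H](O[Si](C)(C)C(C)(C)C)[C@@]1(C)CC=C(O[Si](C)(C)C)C[C@@H]1C(OC)OC
F8 | step 14 | (E)-enyne (C7=C6 alkene, silylalkyne) | C=C[C@@H](O[Si](C)(C)C(C)(C)C)[C@@]1(C)C=C[C@@H](O[Si](CC)(CC)CC)[C@@](C)(O[Si](CC)(CC)CC)[C@@H]1[C@@H](O[Si](CC)(CC)CC)[C@@](O[Si](CC)(CC)CC)(/C=C/C#C[Si](C)(C)C)[C@@H](C)C(=O)OC(C)(C)C
F9 | step 14 | trans alkynyl epoxide (C6–C7) | C=C[C@@H](O[Si](C)(C)C(C)(C)C)[C@@]1(C)C=C[C@@H](O[Si](CC)(CC)CC)[C@@](C)(O[Si](CC)(CC)CC)[C@@H]1[C@@H](O[Si](CC)(CC)CC)[C@@](O[Si](CC)(CC)CC)([C@H]2O[C@@H]2C#C[Si](C)(C)C)[C@@H](C)C(=O)OC(C)(C)C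
F10 | step 17 | pentakis(trimethylsilyl) ether of triene 32 | C=C[C@@H](O[Si](C)(C)C)[C@@]1(C)C=C[C@@H](O[Si](C)(C)C)[C@@](C)(O[Si](C)(C)C)[C@@H]1[C@@H](O[Si](C)(C)C)[C@]2(O[Si](C)(C)C)[C@@H](C)C(=O)O[C@H]2[C@@H](Cl)C(=C)C=C
F11 | step 17 | silylated macrocycle, pentakis(trimethylsilyl) ether of 33 | C=C1/C=C\[C@@H](O[Si](C)(C)C)[C@@]2(C)C=C[C@@H](O[Si](C)(C)C)[C@@](C)(O[Si](C)(C)C)[C@@H]2[C@@H](O[Si](C)(C)C)[C@]2(O[Si](C)(C)C)[C@@H](C)C(=O)O[C@H]2[C@H]1Cl
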